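The ten-membered ring is cut free, not closed. Its C6 oxygen and C10 lie across the ring from each other, so a temporary C6–C10 bond turns it into a cyclopentane (C6–C10) fused to a cycloheptene (C10, C1–C6) carrying the 1,3-diol array O–C6–C10–C1–O. In the key step the C6 alkoxide of the bicyclic monomesylate breaks the shared C6–C10 bond and expels the C1 sulfonate, giving at once the ten-membered ring, the E C1=C10 alkene, the C6 ketone and the ring-cis C4=C5 alkene. The precursor is a trans-fused bicyclo[5.3.0]decene with a C6 tertiary alcohol, an equatorial C1 mesylate cis to the C10 methyl, and the C7 and C8 stereocentres of the target.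

Key step: step 16

Remark on the chemistry (assumption): vinylmagnesium bromide should add to the cyclopentanone face opposite the C1 chain on the neighbouring quaternary C10, so the bicycle is planned trans-fused (C6 hydroxyl and C10 methyl anti), which also holds the equatorial C1 mesylate antiperiplanar to C6–C10; C1, C6 and C10 lose their configuration in the key step in any case.
Names use germacrane numbering (ring C1–C10, lactone carbons C11–C13, C14 methyl, C15 oxymethyl); TBS = tert-butyldimethylsilyl, TES = triethylsilyl, PMB = 4-methoxybenzyl, Ms = methanesulfonyl.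

Step 1
Reactants: 1 2-methylenepropane-1,3-diol
Product: 2 2-[(4-methoxybenzyloxy)methyl]prop-2-en-1-ol
Conditions: NaH (1.0 equiv), THF–DMF, 0 °C; 4-MeOC6H4CH2Cl (1.0 equiv), n-Bu4NI (cat.), 0 °C to rt
Reagents that add atoms: 4-methoxybenzyl chloride, COc1ccc(CCl)cc1
Why: Williamson etherification of the monosodium alkoxide, where one equivalent each of base and halide should leave the mono-ether as the main product, separable from diol and bis-ether.

Step 2
Reactants: 2 2-[(4-methoxybenzyloxy)methyl]prop-2-en-1-ol; 3 triethyl orthoacetate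
Product: 5 ethyl 4-[(4-methoxybenzyloxy)methyl]pent-4-enoate, via ketene acetal 4 (not isolated)
Conditions: EtCO2H (cat.), neat 3, 140 °C, EtOH distilled off
Reagents that add atoms: none
Why: Johnson–Claisen rearrangement, in which acid-catalysed exchange forms ketene acetal 4 and its [3,3] shift makes the C2–C3 bond while turning the former carbinol carbon into the 1,1-disubstituted C4 methylene needed for metathesis.

Step 3
Reactants: 5 ethyl 4-[(4-methoxybenzyloxy)methyl]pent-4-enoate
Product: 6 4-[(4-methoxybenzyloxy)methyl]pent-4-enal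
Conditions: i-Bu2AlH (1.05 equiv), CH2Cl2, −78 °C; aq. potassium sodium tartrate
Reagents that add atoms: none
Why: Partial ester reduction with i-Bu2AlH at −78 °C, which should stop at the aldehyde oxidation level and leave the alkene and the PMB ether alone.

Step 4
Reactants: 7 (R)-4-(TBS-oxy)cyclopent-2-en-1-one
Product: 8 (R)-2-iodo-4-(TBS-oxy)cyclopent-2-en-1-one
Conditions: I2, pyridine–CH2Cl2, 0 °C to rt
Reagents that add atoms: iodine, [I][I]
Why: α-Iodination of the enone by an addition–elimination sequence of the Baylis–Hillman type (pyridine adds at C9, the enolate is iodinated at C10, pyridine leaves), which does not touch the C8 stereocentre.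

Step 5
Reactants: 8 (R)-2-iodo-4-(TBS-oxy)cyclopent-2-en-1-one
Product: 9 (R)-2-methyl-4-(TBS-oxy)cyclopent-2-en-1-one
Conditions: Me4Sn, Pd2(dba)3 (cat.), AsPh3, CuI, NMP, 60 °C
Reagents that add atoms: tetramethylstannane, C[Sn](C)(C)C
Why: Stille coupling of the α-iodoenone with tetramethylstannane, a base-free way to place the C14 methyl on C10 that spares the elimination-prone γ-silyloxy enone.

Step 6
Reactants: 9 (R)-2-methyl-4-(TBS-oxy)cyclopent-2-en-1-one; 6 4-[(4-methoxybenzyloxy)methyl]pent-4-enal
Product: 11 aldol adduct (2R,4S)-2-[(1R)-1-hydroxy-4-(PMB-oxymethyl)pent-4-en-1-yl]-2-methyl-4-(TBS-oxy)cyclopentan-1-one, via lithium enolate 10 (not isolated)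
Conditions: LiBH(s-Bu)3 (1.05 equiv), THF, −78 °C; then 6, −78 °C; AcOH quench at −78 °C
Reagents that add atoms: none
Why: Reductive aldol reaction: conjugate hydride addition gives the C6–C10 enolate 10 regiospecifically, and its aldol addition to 6 through a closed chair transition state on the face anti to the C8 silyloxy group should set quaternary C10 (methyl cis to the C8 oxygen) and the C1 carbinol as drawn, the latter being reset in steps 13 and 14 so that either C1 epimer serves.

Step 7
Reactants: 11 aldol adduct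
Product: 12 C1 triethylsilyl ether of the aldol adduct
Conditions: Et3SiOTf, 2,6-lutidine, CH2Cl2, −78 °C
Reagents that add atoms: triethylsilyl trifluoromethanesulfonate, CC[Si](CC)(CC)OS(=O)(=O)C(F)(F)F
Why: Silylation of the hindered secondary alcohol with the silyl triflate and a hindered pyridine, which blocks retro-aldol cleavage of the quaternary aldol in the two basic steps that follow.

Step 8
Reactants: 13 2-(TBS-oxy)ethanol
Product: 14 2-(TBS-oxy)ethyl trifluoromethanesulfonate
Conditions: Tf2O, 2,6-lutidine, CH2Cl2, −78 °C; used at once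
Reagents that add atoms: trifluoromethanesulfonic anhydride, O=S(=O)(OS(=O)(=O)C(F)(F)F)C(F)(F)F
Why: Triflation of a primary alcohol to give a 2-oxyethyl electrophile reactive enough to alkylate a ketone enolate at −78 °C.

Step 9
Reactants: 12 C1 triethylsilyl ether of the aldol adduct; 14 2-(TBS-oxy)ethyl trifluoromethanesulfonate
Product: 16 C7-alkylated ketone (2R,4S,5R)-2-methyl-2-[(1R)-4-(PMB-oxymethyl)-1-(TES-oxy)pent-4-en-1-yl]-4-(TBS-oxy)-5-[2-(TBS-oxy)ethyl]cyclopentan-1-one, via lithium enolate 15 (not isolated)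
Conditions: LiN(i-Pr)2 (1.1 equiv), THF, −78 °C; then 14, −78 to −50 °C
Reagents that add atoms: none
Why: Enolate alkylation: with C10 quaternary only C7 can be deprotonated (enolate 15), and the triflate should approach anti to the adjacent C8 silyloxy group to give the trans C7/C8 relationship of the target, low temperature and a fast electrophile being chosen to outrun E1cB loss of that group.

Step 10
Reactants: 16 C7-alkylated ketone
Product: 17 C6 vinyl carbinol (1R,2R,4S,5R)-1-vinylcyclopentan-1-ol
Conditions: CeCl3 (anhydrous), CH2=CHMgBr, THF, −78 °C; then H2O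
Reagents that add atoms: vinylmagnesium bromide, C=C[Mg]Br
Why: Organocerium 1,2-addition, non-basic enough not to enolise C7, in which both α-branches (the C1 chain on C10 and the C7 side chain) shield the same face so that the vinyl group should enter cis to the C10 methyl and the C6 hydroxyl end up cis to the C7 chain.

Step 11
Reactants: 17 C6 vinyl carbinol
Product: 18 trans-fused bicyclo[5.3.0]decenol with C1 OTES
Conditions: (H2IMes)(PCy3)Cl2Ru=CHPh (second-generation Grubbs catalyst, 10 mol %), toluene, 80 °C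
Reagents that add atoms: none
Why: Ring-closing metathesis between the C5 vinyl group and the C4 methylene, a 7-membered closure that can only give the ring-cis C4=C5 alkene and whose trans ring fusion is already fixed by step 10.

Step 12
Reactants: 18 trans-fused bicyclo[5.3.0]decenol with C1 OTES
Product: 19 bicyclic 1,6-diol (C1 hydroxyl trans to C10 methyl)
Conditions: PPTS (cat.), MeOH–CH2Cl2 (1:1), 0 °C
Reagents that add atoms: none
Why: Acid-catalysed methanolysis, which cleaves the triethylsilyl ether much faster than the two tert-butyldimethylsilyl ethers and frees the C1 hydroxyl.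

Step 13
Reactants: 19 bicyclic 1,6-diol (C1 hydroxyl trans to C10 methyl)
Product: 20 bicyclic 6-hydroxy-1-ketone
Conditions: Dess–Martin periodinane, CH2Cl2, 0 °C to rt
Reagents that add atoms: none
Why: Dess–Martin oxidation of the secondary C1 alcohol beside the inert tertiary C6 alcohol, which erases the aldol-derived C1 configuration under non-basic conditions that avoid retro-aldol opening.

Step 14
Reactants: 20 bicyclic 6-hydroxy-1-ketone
Product: 21 bicyclic 1,6-diol (C1 hydroxyl cis to C10 methyl)
Conditions: Me4NBH(OAc)3, MeCN–AcOH (1:1), −40 to −20 °C; aq. potassium sodium tartrate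
Reagents that add atoms: none
Why: Saksena–Evans reduction, in which the borohydride bound to the C6 oxygen delivers hydride within the molecule to the C1 carbonyl face on the side of that oxygen, also the face away from the axial C10 methyl, so that the equatorial C1 hydroxyl should come out anti to the C6 hydroxyl and cis to the methyl.

Step 15
Reactants: 21 bicyclic 1,6-diol (C1 hydroxyl cis to C10 methyl)
Product: 22 bicyclic C1 mesylate with free C6 tertiary alcohol
Conditions: MsCl (1.2 equiv), Et3N, CH2Cl2, −20 to 0 °C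
Reagents that add atoms: methanesulfonyl chloride, CS(=O)(=O)Cl
Why: Mesylation through sulfene, which takes the secondary C1 alcohol in preference to the tertiary C6 alcohol and converts it with retention into the nucleofuge.

Step 16
Reactants: 22 bicyclic C1 mesylate with free C6 tertiary alcohol
Product: 24 (7R,8S)-cyclodeca-1(10),4-dien-6-one with E C1=C10 and ring-cis C4=C5, via potassium alkoxide 23 (not isolated)
Conditions: KOt-Bu (1.05 equiv), THF, −40 to 0 °C, short reaction time; pH 7 phosphate buffer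
Reagents that add atoms: none
Why: Grob (Wharton-type) fragmentation of a cyclic 1,3-diol monosulfonate: the lone pair of alkoxide 23 feeds the C6–C10 bond, which breaks as the antiperiplanar C1–O bond ionises, in one concerted, stereospecific event. The closest known case is the conversion of trans-decalin-1,3-diol monosulfonates into (E)-cyclodecenones, run here on a trans-fused bicyclo[5.3.0]decene. No ring is closed: the ten-membered ring appears by cleavage of the bond shared by the five- and seven-membered rings, so the entropic and transannular cost of a medium-ring closure is never paid. No stereocentre is formed, but two alkene geometries are fixed: C1=C10 becomes E because the mesylate is cis to the C10 methyl, and C4=C5 stays ring-cis as inherited from the cycloheptene. The step needs fragmentation to beat oxetane formation and E2 loss of the mesylate, which the trans ring fusion secures by holding the equatorial C1–O bond anti to C6–C10, and it needs the β-silyloxy enone to survive, which the single equivalent of base (used up as potassium mesylate forms) and the low temperature should secure.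

Step 17
Reactants: 24 (7R,8S)-cyclodeca-1(10),4-dien-6-one
Product: 25 (6R)-allylic alcohol
Conditions: NaBH4, CeCl3·7H2O, MeOH, −78 °C
Reagents that add atoms: none
Why: Luche 1,2-reduction carried out at once on the sensitive β-silyloxy enone, in which hydride should attack the outer face of the ring carbonyl anti to the C7 side chain standing roughly perpendicular to it, giving the (6R)-alcohol with the hydroxyl trans to the C7 chain and cis to the C8 oxygen.

Step 18
Reactants: 26 (S)-3-bromo-2-hydroxy-2-methylpropanoic acid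
Product: 28 (R)-2,3-dihydroxy-2-methylpropanoic acid, via sodium glycidate 27 (not isolated)
Conditions: NaOH (3 equiv), H2O, 0 °C then 80 °C; then HCl to pH 2
Reagents that add atoms: sodium hydroxide, [Na+].[OH-]
Why: Intramolecular Williamson closure to glycidate 27 followed by hydroxide opening at its primary carbon, which exchanges bromide for hydroxyl without touching the quaternary stereocentre (the descriptor changes from S to R only because the priorities change).

Step 19
Reactants: 28 (R)-2,3-dihydroxy-2-methylpropanoic acid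
Product: 29 (R)-2,2,4-trimethyl-1,3-dioxolane-4-carboxylic acid
Conditions: 2-methoxypropene, PPTS (cat.), DMF, 0 °C to rt; aqueous work-up at pH 4
Reagents that add atoms: 2-methoxypropene, C=C(C)OC
Why: Acid-catalysed ketalisation of the 1,2-diol with the enol ether, any mixed ketal ester formed at the carboxyl group being hydrolysed during work-up.

Step 20
Reactants: 25 (6R)-allylic alcohol; 29 (R)-2,2,4-trimethyl-1,3-dioxolane-4-carboxylic acid
Product: 31 C6 acetonide ester, via mixed anhydride 30 (not isolated)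
Conditions: 29, 2,4,6-Cl3C6H2COCl, Et3N, THF, rt; then 25, DMAP, toluene, rt
Reagents that add atoms: none
Why: Yamaguchi esterification through mixed anhydride 30, suited to a hindered allylic alcohol and an α-quaternary acid that cannot racemise, with retention at C6 because the C6–O bond is not broken.

Step 21
Reactants: 31 C6 acetonide ester
Product: 32 8,12-diol
Conditions: HF·pyridine, pyridine, THF, 0 °C to rt
Reagents that add atoms: none
Why: Fluoride cleavage of both silyl ethers under buffered acidic conditions that should leave the acetonide, the PMB ether and the C6 ester (no acyl shift without base) in place.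

Step 22
Reactants: 32 8,12-diol
Product: 35 11,13-dihydro 12,8-lactone, via hydroxy aldehyde 33 (not isolated), via lactol 34 (not isolated)
Conditions: TEMPO (20 mol %), PhI(OAc)2 (2.5 equiv), CH2Cl2, rt
Reagents that add atoms: none
Why: Oxidative lactonisation, in which the oxoammonium salt oxidises the primary C12 alcohol to aldehyde 33, the C8 hydroxyl closes lactol 34 (5-exo-trig) and a second oxidation gives the γ-lactone trans-fused at C7–C8 without touching either stereocentre.

Step 23
Reactants: 35 11,13-dihydro 12,8-lactone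
Product: 39 C11 methylene lactone (PMB ether), via lithium enolate 36 (not isolated), via Mannich base 37 (not isolated), via ammonium iodide 38 (not isolated)
Conditions: LiN(i-Pr)2 (1.1 equiv), THF, −78 °C; CH2=NMe2+ I−, −78 °C to rt; then MeI, MeOH, rt; then aq. NaHCO3, CH2Cl2
Reagents that add atoms: N,N-dimethylmethyleneiminium iodide, C=[N+](C)C.[I-]
Why: Eschenmoser methylenation: lactone enolate 36 (the C6 ester has no α-hydrogen) undergoes a Mannich reaction to 37, and quaternisation to 38 followed by mild-base elimination of trimethylamine should leave the C11=C13 methylene.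

Step 24
Reactants: 39 C11 methylene lactone (PMB ether)
Product: 40 C15 allylic alcohol
Conditions: DDQ, CH2Cl2–pH 7 buffer (10:1), 0 °C
Reagents that add atoms: none
Why: Oxidative PMB cleavage by DDQ through the benzylic cation, in a buffered two-phase medium that protects the acid-sensitive 1,5-diene and the allylic ester.

Step 25
Reactants: 40 C15 allylic alcohol
Product: 41 C15 acetate with acetonide
Conditions: Ac2O, pyridine, DMAP (cat.), CH2Cl2, 0 °C
Reagents that add atoms: acetic anhydride, CC(=O)OC(C)=O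
Why: Acetylation under nucleophilic catalysis of the only free hydroxyl, the primary allylic C15 alcohol.

Step 26
Reactants: 41 C15 acetate with acetonide
Product: 42 CNP0426025.2
Conditions: AcOH–H2O (4:1), 40 °C
Reagents that add atoms: none
Why: Hydrolysis of the terminal acetonide with weak aqueous acid, chosen to free the diol without transannular cyclisation of the 1(10),4-diene or solvolysis of the allylic esters.

Compound list
1 | 2-methylenepropane-1,3-diol | C=C(CO)CO | starting material
2 | 2-[(4-methoxybenzyloxy)methyl]prop-2-en-1-ol | C=C(CO)COCc1ccc(OC)cc1 | intermediate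
3 | triethyl orthoacetate | CCOC(C)(OCC)OCC | starting material
4 | ketene acetal, 1-ethoxyvinyl 2-[(4-methoxybenzyloxy)methyl]allyl ether | C=C(OCC)OCC(=C)COCc1ccc(OC)cc1 | intermediate
5 | ethyl 4-[(4-methoxybenzyloxy)methyl]pent-4-enoate | CCOC(=O)CCC(=C)COCc1ccc(OC)cc1 | intermediate
6 | 4-[(4-methoxybenzyloxy)methyl]pent-4-enal (C1–C4 and C15) | O=CCCC(=C)COCc1ccc(OC)cc1 | intermediate
7 | (R)-4-(tert-butyldimethylsilyloxy)cyclopent-2-en-1-one | O=C1C=C[C@H](O[Si](C)(C)C(C)(C)C)C1 | starting material
8 | (R)-4-(tert-butyldimethylsilyloxy)-2-iodocyclopent-2-en-1-one | O=C1C(I)=C[C@H](O[Si](C)(C)C(C)(C)C)C1 | intermediate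
9 | (R)-4-(tert-butyldimethylsilyloxy)-2-methylcyclopent-2-en-1-one | O=C1C(C)=C[C@H](O[Si](C)(C)C(C)(C)C)C1 | intermediate
10 | lithium (S)-4-(tert-butyldimethylsilyloxy)-2-methylcyclopent-1-en-1-olate (C6–C10 enolate) | [Li]OC1=C(C)C[C@H](O[Si](C)(C)C(C)(C)C)C1 | intermediate
11 | (2R,4S)-2-[(1R)-1-hydroxy-4-(PMB-oxymethyl)pent-4-en-1-yl]-2-methyl-4-(TBS-oxy)cyclopentan-1-one (C10 methyl cis to C8 OTBS) | O=C1C[C@@H](O[Si](C)(C)C(C)(C)C)C[C@]1(C)[C@H](O)CCC(=C)COCc1ccc(OC)cc1 | intermediate
12 | (2R,4S)-2-methyl-2-[(1R)-4-(PMB-oxymethyl)-1-(TES-oxy)pent-4-en-1-yl]-4-(TBS-oxy)cyclopentan-1-one | O=C1C[C@@H](O[Si](C)(C)C(C)(C)C)C[C@]1(C)[C@H](O[Si](CC)(CC)CC)CCC(=C)COCc1ccc(OC)cc1 | intermediate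
13 | 2-(tert-butyldimethylsilyloxy)ethanol | OCCO[Si](C)(C)C(C)(C)C | starting material
14 | 2-(tert-butyldimethylsilyloxy)ethyl trifluoromethanesulfonate | O=S(=O)(OCCO[Si](C)(C)C(C)(C)C)C(F)(F)F | intermediate
15 | lithium enolate of 12 (C6–O–Li, C6=C7) | [Li]OC1=C[C@@H](O[Si](C)(C)C(C)(C)C)C[C@]1(C)[C@H](O[Si](CC)(CC)CC)CCC(=C)COCc1ccc(OC)cc1 | intermediate
16 | (2R,4S,5R)-2-methyl-2-[(1R)-4-(PMB-oxymethyl)-1-(TES-oxy)pent-4-en-1-yl]-4-(TBS-oxy)-5-[2-(TBS-oxy)ethyl]cyclopentan-1-one (C7 chain trans to C8 OTBS, cis to the C1 chain) | O=C1[C@H](CCO[Si](C)(C)C(C)(C)C)[C@@H](O[Si](C)(C)C(C)(C)C)C[C@]1(C)[C@H](O[Si](CC)(CC)CC)CCC(=C)COCc1ccc(OC)cc1 | intermediate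
17 | (1R,2R,4S,5R)-2-methyl-2-[(1R)-4-(PMB-oxymethyl)-1-(TES-oxy)pent-4-en-1-yl]-4-(TBS-oxy)-5-[2-(TBS-oxy)ethyl]-1-vinylcyclopentan-1-ol (vinyl cis to C10 methyl, hydroxyl cis to C7 chain) | O[C@]1(C=C)[C@H](CCO[Si](C)(C)C(C)(C)C)[C@@H](O[Si](C)(C)C(C)(C)C)C[C@]1(C)[C@H](O[Si](CC)(CC)CC)CCC(=C)COCc1ccc(OC)cc1 | intermediate
18 | (1R,6R,7R,8S,10R)-trans-fused bicyclo[5.3.0]decene (cyclopentane C6–C10, cycloheptene C10, C1–C6 with C4=C5): 6-OH, 1-OTES trans to 10-methyl, 4-CH2OPMB, 7-CH2CH2OTBS, 8-OTBS | O[C@@]12C=C(COCc3ccc(OC)cc3)CC[C@@H](O[Si](CC)(CC)CC)[C@@]1(C)C[C@H](O[Si](C)(C)C(C)(C)C)[C@H]2CCO[Si](C)(C)C(C)(C)C | intermediate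
19 | (1R,6R,7R,8S,10R)-bicyclic 1,6-diol, 1-OH trans to 10-methyl | O[C@@]12C=C(COCc3ccc(OC)cc3)CC[C@@H](O)[C@@]1(C)C[C@H](O[Si](C)(C)C(C)(C)C)[C@H]2CCO[Si](C)(C)C(C)(C)C | intermediate
20 | (6R,7R,8S,10S)-bicyclic 6-hydroxy-1-ketone | O[C@@]12C=C(COCc3ccc(OC)cc3)CCC(=O)[C@@]1(C)C[C@H](O[Si](C)(C)C(C)(C)C)[C@H]2CCO[Si](C)(C)C(C)(C)C | intermediate
21 | (1S,6R,7R,8S,10R)-bicyclic 1,6-diol, 1-OH cis to 10-methyl and anti to 6-OH | O[C@@]12C=C(COCc3ccc(OC)cc3)CC[C@H](O)[C@@]1(C)C[C@H](O[Si](C)(C)C(C)(C)C)[C@H]2CCO[Si](C)(C)C(C)(C)C | intermediate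
22 | (1S,6R,7R,8S,10R)-trans-fused bicyclo[5.3.0]decenol: C6 tertiary alcohol, equatorial C1 mesylate cis to 10-methyl, 4-CH2OPMB, 7-CH2CH2OTBS, 8-OTBS (key-step precursor) | O[C@@]12C=C(COCc3ccc(OC)cc3)CC[C@H](OS(C)(=O)=O)[C@@]1(C)C[C@H](O[Si](C)(C)C(C)(C)C)[C@H]2CCO[Si](C)(C)C(C)(C)C | intermediate
23 | potassium C6 alkoxide of 22 | [K]O[C@@]12C=C(COCc3ccc(OC)cc3)CC[C@H](OS(C)(=O)=O)[C@@]1(C)C[C@H](O[Si](C)(C)C(C)(C)C)[C@H]2CCO[Si](C)(C)C(C)(C)C | intermediate
24 | (7R,8S)-ten-membered 1(10)E,4-dien-6-one (C4=C5 ring-cis): 8-OTBS, 7-CH2CH2OTBS, 4-CH2OPMB, 10-methyl (key-step product) | CC(C)(C)[Si](C)(C)O[C@H]1C/C(C)=C/CC/C(COCc2ccc(OC)cc2)=C\C(=O)[C@@H]1CCO[Si](C)(C)C(C)(C)C | intermediate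
25 | (6R,7S,8S)-6-alcohol of 24 (6-OH trans to C7 chain, cis to 8-OTBS) | CC(C)(C)[Si](C)(C)O[C@H]1C/C(C)=C/CC/C(COCc2ccc(OC)cc2)=C\[C@@H](O)[C@@H]1CCO[Si](C)(C)C(C)(C)C | intermediate
26 | (S)-3-bromo-2-hydroxy-2-methylpropanoic acid | OC(=O)[C@](C)(O)CBr | starting material
27 | sodium (R)-2-methyloxirane-2-carboxylate | [Na+].[O-]C(=O)[C@@]1(C)CO1 | intermediate
28 | (R)-2,3-dihydroxy-2-methylpropanoic acid | OC(=O)[C@](C)(O)CO | intermediate
29 | (R)-2,2,4-trimethyl-1,3-dioxolane-4-carboxylic acid | OC(=O)[C@@]1(C)COC(C)(C)O1 | intermediate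
30 | mixed anhydride of 29 with 2,4,6-trichlorobenzoic acid | O=C(OC(=O)[C@@]1(C)COC(C)(C)O1)c1c(Cl)cc(Cl)cc1Cl | intermediate
31 | (6R,7S,8S)-6-O-[(R)-2,2,4-trimethyl-1,3-dioxolane-4-carbonyl] ester of 25 | CC(C)(C)[Si](C)(C)O[C@H]1C/C(C)=C/CC/C(COCc2ccc(OC)cc2)=C\[C@@H](OC(=O)[C@@]2(C)COC(C)(C)O2)[C@@H]1CCO[Si](C)(C)C(C)(C)C | intermediate
32 | (6R,7R,8S)-8,12-diol with C6 acetonide ester and 15-OPMB | O[C@H]1C/C(C)=C/CC/C(COCc2ccc(OC)cc2)=C\[C@@H](OC(=O)[C@@]2(C)COC(C)(C)O2)[C@@H]1CCO | intermediate
33 | 8-hydroxy-12-aldehyde | O[C@H]1C/C(C)=C/CC/C(COCc2ccc(OC)cc2)=C\[C@@H](OC(=O)[C@@]2(C)COC(C)(C)O2)[C@@H]1CC=O | intermediate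
34 | 12,8-lactol (C12 epimers) | OC1O[C@H]2C/C(C)=C/CC/C(COCc3ccc(OC)cc3)=C\[C@@H](OC(=O)[C@@]3(C)COC(C)(C)O3)[C@@H]2C1 | intermediate
35 | (6R,7R,8S)-11,13-dihydro 12,8-lactone, trans-fused, with C6 acetonide ester and 15-OPMB | O=C1O[C@H]2C/C(C)=C/CC/C(COCc3ccc(OC)cc3)=C\[C@@H](OC(=O)[C@@]3(C)COC(C)(C)O3)[C@@H]2C1 | intermediate
36 | lithium enolate of lactone 35 (C12–O–Li, C11=C12) | [Li]OC1O[C@H]2C/C(C)=C/CC/C(COCc3ccc(OC)cc3)=C\[C@@H](OC(=O)[C@@]3(C)COC(C)(C)O3)[C@@H]2C=1 | intermediate
37 | Mannich base, 11-(dimethylaminomethyl) lactone (C11 epimers) | CN(C)CC1C(=O)O[C@H]2C/C(C)=C/CC/C(COCc3ccc(OC)cc3)=C\[C@@H](OC(=O)[C@@]3(C)COC(C)(C)O3)[C@H]12 | intermediate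
38 | trimethylammonium iodide of 37 | C[N+](C)(C)CC1C(=O)O[C@H]2C/C(C)=C/CC/C(COCc3ccc(OC)cc3)=C\[C@@H](OC(=O)[C@@]3(C)COC(C)(C)O3)[C@H]12.[I-] | intermediate
39 | (6R,7R,8S)-11(13)-methylene 12,8-lactone with C6 acetonide ester and 15-OPMB | C=C1C(=O)O[C@H]2C/C(C)=C/CC/C(COCc3ccc(OC)cc3)=C\[C@@H](OC(=O)[C@@]3(C)COC(C)(C)O3)[C@H]12 | intermediate
40 | 15-alcohol of 39 | C=C1C(=O)O[C@H]2C/C(C)=C/CC/C(CO)=C\[C@@H](OC(=O)[C@@]3(C)COC(C)(C)O3)[C@H]12 | intermediate
41 | 15-acetate with C6 acetonide ester | C=C1C(=O)O[C@H]2C/C(C)=C/CC/C(COC(C)=O)=C\[C@@H](OC(=O)[C@@]3(C)COC(C)(C)O3)[C@H]12 | intermediate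
42 | CNP0426025.2, (6R,7R,8S)-15-acetoxy-6-[(2R)-2,3-dihydroxy-2-methylpropanoyloxy]germacra-1(10)E,4,11(13)-trien-12,8-olide (C4=C5 ring-cis) | C=C1C(=O)O[C@H]2C/C(C)=C/CC/C(COC(C)=O)=C\[C@@H](OC(=O)[C@](C)(O)CO)[C@H]12 | target

Total step count: 26.
Longest linear sequence: 21 steps, from 1 to 42 (steps 1–3, 6, 7, 9–17 and 20–26).

Steps most likely to fail:

Step 16, the fragmentation. If any alkoxide outlives the cleavage, the newly formed β-silyloxy enone can lose the C8 silyloxy group by E1cB elimination or epimerise at C7. Fallback, a tandem reductive fragmentation: setting out from 22, the alkoxide is generated with KOt-Bu in THF at −40 °C in the presence of LiBH4, so that the dienone is reduced to the allylic alcohol as fast as it forms and never accumulates beside base. This comes back to the route at 25 and makes no new compound (F0).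

Step 9, the C7 alkylation. Enolate 15 may expel the C8 silyloxy group (E1cB) faster than it is alkylated, or be alkylated on oxygen. Fallback, side chain before the quaternary centre: setting out from 9, deprotonation with LiN(i-Pr)2 at −78 °C should give the cross-conjugated lithium dienolate F1, whose elimination would have to produce an antiaromatic cyclopentadienone and should therefore be slow. Alkylation with 14 anti to the silyloxy group should give the trans-4,5-disubstituted enone F2. Conjugate reduction with LiBH(s-Bu)3 should give lithium enolate F3, which adds to aldehyde 6 to give hydroxy ketone F4. Silylation with Et3SiOTf and 2,6-lutidine comes back to the route at 16.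

Step 17, the C6 reduction. Hydride may be delivered to the other face of the ring carbonyl (poor or reversed facial selectivity); this is the least certain stereochemical prediction of the route. Fallback, an inverting esterification: setting out from 24, the reduction product of opposite configuration, the (6S)-allylic alcohol F5, is esterified with acid 29 under Mitsunobu conditions (PPh3, DIAD, toluene, 0 °C to rt) with SN2 inversion at C6, coming back to the route at 31.

Further compounds
F0 | step 16 | none | none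
F1 | step 9 | lithium dienolate of 9 (C6–O–Li, C6=C7, C9=C10) | [Li]OC1=C[C@@H](O[Si](C)(C)C(C)(C)C)C=C1C
F2 | step 9 | (4S,5R)-2-methyl-4-(TBS-oxy)-5-[2-(TBS-oxy)ethyl]cyclopent-2-en-1-one (trans) | O=C1C(C)=C[C@H](O[Si](C)(C)C(C)(C)C)[C@H]1CCO[Si](C)(C)C(C)(C)C
F3 | step 9 | lithium C6–C10 enolate from conjugate reduction of F2 | [Li]OC1=C(C)C[C@H](O[Si](C)(C)C(C)(C)C)[C@H]1CCO[Si](C)(C)C(C)(C)C
F4 | step 9 | (2R,4S,5R)-2-[(1R)-1-hydroxy-4-(PMB-oxymethyl)pent-4-en-1-yl]-2-methyl-4-(TBS-oxy)-5-[2-(TBS-oxy)ethyl]cyclopentan-1-one | O=C1[C@H](CCO[Si](C)(C)C(C)(C)C)[C@@H](O[Si](C)(C)C(C)(C)C)C[C@]1(C)[C@H](O)CCC(=C)COCc1ccc(OC)cc1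
F5 | step 17 | (6S,7S,8S)-6-alcohol of 24 (C6 epimer of 25) | CC(C)(C)[Si](C)(C)O[C@H]1C/C(C)=C/CC/C(COCc2ccc(OC)cc2)=C\[C@H](O)[C@@H]1CCO[Si](C)(C)C(C)(C)C
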